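**Retrosynthetic overview**
1. The strategy rests on the succinimide ring (C13, C14, C15, N, C16). It is a succinic anhydride with the ring O exchanged for NH, and both carbonyl carbons C15 and C16 are CO. Cutting C14–C15 and C13–C16 leads back to the C13–C14 terminal oxirane.
2. The threo (12S,13S) C12-silyloxy epoxide comes from the C12 aldehyde by catalyst-controlled vinylation (12R), Sharpless epoxidation (13S), Mitsunobu inversion (12S) and silylation. The single SN2 inversion in the second CO insertion then gives 13R.
3. The aldehyde comes from (+)-sclareolide, which supplies rings A/B and C5, C9, C10. The sequence is C2–H chlorination, lactone opening and dehydration, alkene shift to Δ7, allylic oxidation at C6, and deconjugation back to the 8(17)-alkene.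
4. The 8(17)-en-6-one conjugates readily with base, so it is carried as its 6β-triethylsilyl ether (a spectator change in the key pair, with C12 then protected as the sturdier TBS ether). The ketone is restored by oxidation after the imide is closed.
5. Ring order: A/B decalin (bought) → oxirane → β-lactone → anhydride → imide (3 → 4 → 5 ring atoms, then O → N).

Key step: step 14

Assumption: labdane numbering is used (C17 = exocyclic CH2, C15/C16 = imide carbonyls). Chloroamide 2, the cobalt salen complex and the aluminium porphyrin cobaltate are taken as purchasable or made by routine preparations that are not counted. The temporary C6 carbinol is drawn 6β and its configuration has no bearing on the target.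

**Step 1**
Reactants: 1 (+)-sclareolide; 2 N-tert-butyl-N-chloro-3,5-bis(trifluoromethyl)benzamide
Product: 3 2α-chlorosclareolide
Conditions: 2, Cs2CO3, PhH, visible light, 55 °C
Reagents that add atoms: N-tert-butyl-N-chloro-3,5-bis(trifluoromethyl)benzamide, CC(C)(C)N(Cl)C(=O)c1cc(cc(c1)C(F)(F)F)C(F)(F)F
Why: Radical-chain aliphatic C–H chlorination with an N-chloroamide, in which the bulky electrophilic amidyl radical abstracts H from C2 (the least hindered methylene and the one farthest from the lactone) and Cl transfer from the α face, away from the axial C10 and C4β methyls, should set the equatorial 2α-chloride.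

**Step 2**
Reactants: 3 2α-chlorosclareolide
Product: 4 2α-chloro-8α-hydroxy-13,14,15,16-tetranorlabdan-12-oic acid N-methoxy-N-methylamide
Conditions: MeNH(OMe)·HCl, AlMe3, CH2Cl2, 0 °C → rt
Reagents that add atoms: N,O-dimethylhydroxylamine hydrochloride, CNOC.Cl
Why: Aluminium-amide aminolysis of a lactone (Weinreb amide formation) cleaves only the acyl C–O bond, so C8 keeps its 8α-oxygen and the secondary chloride is untouched.

**Step 3**
Reactants: 4 hydroxy Weinreb amide
Product: 5 2α-chloro-13,14,15,16-tetranorlabd-8(17)-en-12-oic acid Weinreb amide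
Conditions: SOCl2, pyridine, CH2Cl2, −78 °C
Reagents that add atoms: none
Why: Chlorosulfite E2 dehydration, in which the equatorial 8α leaving group has antiperiplanar hydrogens only on the C17 methyl, so the exocyclic 8(17)-alkene should prevail at low temperature.

**Step 4**
Reactants: 5 8(17)-ene Weinreb amide
Product: 6 2α-chloro-13,14,15,16-tetranorlabd-7-en-12-oic acid Weinreb amide
Conditions: (salen-tBu,tBu)CoCl (3 mol %), PhSiH3 (6 mol %), PhH, rt
Reagents that add atoms: none
Why: Cobalt-hydride hydrogen-atom-transfer (MHAT) alkene isomerisation, in which H• adds to C17 to give the tertiary C8 radical and is taken back from the exposed C7 methylene rather than the shielded tertiary C9–H, moving the alkene to Δ7 and leaving C9 intact.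

**Step 5**
Reactants: 6 Δ7-alkene Weinreb amide
Product: 7 2α-chloro-6-oxo-13,14,15,16-tetranorlabd-7-en-12-oic acid Weinreb amide
Conditions: CrO3, 3,5-dimethylpyrazole, CH2Cl2, −20 °C
Reagents that add atoms: chromium trioxide, O=[Cr](=O)=O
Why: Chromium(VI)–dimethylpyrazole allylic oxidation of a trisubstituted cyclohexene, where only the ring methylene C6 among the allylic sites can become an enone carbonyl, as in drim-7-ene → drim-7-en-6-one and Δ5-steroid → 7-ketone oxidations.

**Step 6**
Reactants: 7 7-en-6-one Weinreb amide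
Product: 10 2α-chloro-6β-hydroxy-13,14,15,16-tetranorlabd-8(17)-en-12-oic acid Weinreb amide, via potassium 6,8(17)-dienolate 8 (not isolated), via 8(17)-en-6-one 9 (not isolated)
Conditions: 7 added to KHMDS (2 equiv), THF, −78 °C; AcOH, −78 °C; then CeCl3·7H2O, NaBH4, MeOH, −78 → 0 °C
Reagents that add atoms: none
Why: Deconjugative kinetic protonation of an extended dienolate followed by Luche reduction, in which the hindered base can reach only C17–H3 (C5–H lies between two quaternary carbons and C9–H is tertiary), C7 protonation gives the β,γ-enone, and this is reduced at once from the open α face (β face blocked by the C10 and C4β methyls) to the 6β-alcohol.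

**Step 7**
Reactants: 10 6β-alcohol
Product: 11 2α-chloro-6β-(triethylsilyloxy)-13,14,15,16-tetranorlabd-8(17)-en-12-oic acid Weinreb amide
Conditions: TESOTf, 2,6-lutidine, CH2Cl2, 0 °C
Reagents that add atoms: triethylsilyl triflate, CC[Si](CC)(CC)OS(=O)(=O)C(F)(F)F
Why: Silyl triflate silylation is strong enough for the crowded axial 6β-alcohol and masks C6 at the alcohol level through every basic, Lewis acidic and nucleophilic step that follows.

**Step 8**
Reactants: 11 TES ether Weinreb amide
Product: 12 2α-chloro-6β-(triethylsilyloxy)-13,14,15,16-tetranorlabd-8(17)-en-12-al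
Conditions: DIBAL-H, THF, −78 °C; Rochelle salt
Reagents that add atoms: none
Why: In the Weinreb amide reduction the chelated aluminium hemiaminal persists until work-up, so reduction stops at the aldehyde.

**Step 9**
Reactants: 12 aldehyde; 13 vinylmagnesium bromide
Product: 14 (12R)-2α-chloro-6β-(triethylsilyloxy)-15,16-dinorlabda-8(17),13-dien-12-ol
Conditions: 13, ZnCl2, Et2O, then 1,4-dioxane, filter; (−)-MIB (10 mol %), toluene, 0 °C
Reagents that add atoms: vinylmagnesium bromide, C=C[Mg]Br
Why: Amino-alcohol-catalysed asymmetric addition of divinylzinc to an aldehyde, in which the (−)-ligand directs vinyl to the Si face to give 12R under catalyst control (the ring stereocentres are remote), and any 12S epimer is rejected in step 10.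

**Step 10**
Reactants: 14 (12R)-allylic alcohol
Product: 15 (12R,13S)-13,14-epoxy alcohol (erythro)
Conditions: Ti(OiPr)4 (0.2 equiv), D-(−)-DIPT (0.25 equiv), TBHP (decane), 4 Å MS, CH2Cl2, −20 °C
Reagents that add atoms: tert-butyl hydroperoxide, CC(C)(C)OO
Why: Sharpless asymmetric epoxidation in its matched, kinetic-resolution mode, in which D-(−)-DIPT makes the 12R carbinol the fast series and gives the erythro (12R,13S) epoxy alcohol, with titanium delivering oxygen only to the alkene of the bound allylic alcohol so that C8=C17 is spared.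

**Step 11**
Reactants: 15 erythro epoxy alcohol
Product: 16 (12S,13S)-13,14-epoxy-12-(4-nitrobenzoate)
Conditions: 4-O2NC6H4CO2H, PPh3, DIAD, toluene, 0 °C → rt
Reagents that add atoms: 4-nitrobenzoic acid, O=C(O)c1ccc(cc1)[N+](=O)[O-]
Why: In the Mitsunobu reaction, SN2 displacement of the oxyphosphonium ion by the carboxylate inverts C12 (R → S) without touching the oxirane or C13, turning erythro into threo.

**Step 12**
Reactants: 16 4-nitrobenzoate
Product: 17 (12S,13S)-13,14-epoxy-12-ol (threo)
Conditions: K2CO3 (0.2 equiv), MeOH, 0 °C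
Reagents that add atoms: none
Why: Carbonate-catalysed transesterification cleaves the activated ester at its acyl carbon, so C12–O stays intact, and it is fast at 0 °C relative to Payne migration, which for the threo isomer would lead to the less stable cis-epoxide.

**Step 13**
Reactants: 17 threo epoxy alcohol
Product: 18 (12S,13S)-12-(tert-butyldimethylsilyloxy)-13,14-epoxide (key precursor)
Conditions: TBSCl, imidazole, DMAP (cat.), DMF, rt
Reagents that add atoms: tert-butyldimethylsilyl chloride, CC(C)(C)[Si](C)(C)Cl
Why: Imidazole-promoted silylation is mild enough for the oxirane and caps the only protic group, which would otherwise intercept acyl cobalt, β-lactone or anhydride in step 14.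

**Step 14**
Reactants: 18 threo silyloxy epoxide; 19 carbon monoxide
Product: 21 (12S,13R)-12-(tert-butyldimethylsilyloxy) succinic anhydride, via (12S,13S)-β-lactone 20 (not isolated)
Conditions: [(ClTPP)Al(THF)2][Co(CO)4] (5 mol %; ClTPP = meso-tetrakis(4-chlorophenyl)porphyrinate), CO (60 bar), 1,4-dioxane, 90 °C
Reagents that add atoms: carbon monoxide, [C-]#[O+]
Why: The aluminium porphyrin cation binds the oxirane oxygen, [Co(CO)4]− opens it by SN2 at the unhindered C14 methylene, CO inserts into C14–Co (C14–C15), and the C13 aluminium alkoxide attacks the acyl cobalt in a 4-exo-trig closure to give β-lactone 20 with C13–O untouched. In the second cycle the same ion pair activates 20 at its carbonyl oxygen, cobaltate displaces the carboxylate at C13 by SN2 (alkyl C–O cleavage, inversion), CO inserts with retention (C13–C16), and the aluminium carboxylate closes on the acyl cobalt in a 5-exo-trig mode to release anhydride 21. This is the known Lewis acid–cobaltate double carbonylation of terminal epoxides to succinic anhydrides through β-lactones, which is stereospecific with one net inversion at the substituted carbon. C13 is therefore controlled by the substrate alone, with 13S in 18 becoming 13R in 21, while C12 is a spectator and stays S. The step needs terminal regioselectivity in the first opening, secured by the contrast between the C14 CH2 and the branched, inductively deactivated C13; it also needs clean SN2 rather than ionisation or elimination at C13, secured by the electron-withdrawing C12 silyloxy group and by high CO pressure that traps the alkyl cobalt before β-hydride or β-silyloxy loss. The equatorial C2 chloride, both silyl ethers and the 1,1-disubstituted alkene offer no competing Lewis basic or electrophilic site under anhydrous aprotic conditions.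

**Step 15**
Reactants: 21 anhydride; 22 ammonia
Product: 25 6β-(triethylsilyloxy)-12-(tert-butyldimethylsilyloxy) succinimide, via C15-carboxamide/C16-carboxylic acid 23 (not isolated), via C16-carboxamide/C15-carboxylic acid 24 (not isolated)
Conditions: NH3 (0.5 M in dioxane, 1.05 equiv), THF, 0 °C → rt; Ar sparge; then CDI (1.5 equiv), same flask, rt → 45 °C; aqueous work-up
Reagents that add atoms: ammonia, N
Why: Aminolysis of a cyclic anhydride followed in the same flask by carbonyldiimidazole-mediated dehydrative imide closure (as used for succinimides and glutarimides), in which one equivalent of ammonia in an aprotic solvent opens 21 at either carbonyl (mainly the less hindered C15) to the free amic acids 23 and 24, each acid is activated as its acyl imidazole and the primary amide nitrogen closes on it in a 5-exo-trig mode, so both regioisomers converge on the single imide 25, no ammonium salt is left to divert the acyl imidazole, and C13 is not enolised by the weak base imidazole.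

**Step 16**
Reactants: 25 bis-silyl imide
Product: 26 6β-hydroxy-12-OTBS imide
Conditions: HF·pyridine, excess pyridine, THF, 0 °C
Reagents that add atoms: none
Why: Selective desilylation relies on the large lability gap between triethylsilyl and tert-butyldimethylsilyl ethers toward buffered HF.

**Step 17**
Reactants: 26 6β-alcohol
Product: 27 6-oxo-12-OTBS imide
Conditions: Dess–Martin periodinane, pyridine, CH2Cl2, 0 °C
Reagents that add atoms: none
Why: Dess–Martin oxidation under pyridine buffer is neutral and non-enolising, is the standard way from a homoallylic alcohol to a β,γ-unsaturated ketone without conjugation, and removes the temporary C6 stereocentre.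

**Step 18**
Reactants: 27 6-oxo-12-OTBS imide
Product: 28 haterumaimide G
Conditions: HF·pyridine, MeCN, 0 °C → rt
Reagents that add atoms: none
Why: Fluoride-mediated desilylation in a weakly acidic buffered medium avoids the base that would trigger retro-aldol or lactone–amide isomerisation of the β-hydroxy imide and migration of the 8(17)-alkene into conjugation.

**Compound list**
1 | (+)-sclareolide | C[C@@]12CC[C@H]3C(C)(C)CCC[C@]3(C)[C@H]1CC(=O)O2 | starting material
2 | N-tert-butyl-N-chloro-3,5-bis(trifluoromethyl)benzamide | CC(C)(C)N(Cl)C(=O)c1cc(cc(c1)C(F)(F)F)C(F)(F)F | starting material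
3 | 2α-chlorosclareolide | C[C@@]12CC[C@H]3C(C)(C)C[C@H](Cl)C[C@]3(C)[C@H]1CC(=O)O2 | intermediate
4 | 2α-chloro-8α-hydroxy Weinreb amide | C[C@@]1(O)CC[C@H]2C(C)(C)C[C@H](Cl)C[C@]2(C)[C@H]1CC(=O)N(C)OC | intermediate
5 | 2α-chloro-8(17)-ene Weinreb amide | C=C1CC[C@H]2C(C)(C)C[C@H](Cl)C[C@]2(C)[C@H]1CC(=O)N(C)OC | intermediate
6 | 2α-chloro-7-ene Weinreb amide | CC1=CC[C@H]2C(C)(C)C[C@H](Cl)C[C@]2(C)[C@H]1CC(=O)N(C)OC | intermediate
7 | 2α-chloro-7-en-6-one Weinreb amide | CC1=CC(=O)[C@H]2C(C)(C)C[C@H](Cl)C[C@]2(C)[C@H]1CC(=O)N(C)OC | intermediate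
8 | potassium 6,8(17)-dienolate | C=C1C=C([O-])[C@H]2C(C)(C)C[C@H](Cl)C[C@]2(C)[C@H]1CC(=O)N(C)OC.[K+] | intermediate
9 | 2α-chloro-8(17)-en-6-one Weinreb amide | C=C1CC(=O)[C@H]2C(C)(C)C[C@H](Cl)C[C@]2(C)[C@H]1CC(=O)N(C)OC | intermediate
10 | 2α-chloro-6β-hydroxy-8(17)-ene Weinreb amide | C=C1C[C@@H](O)[C@H]2C(C)(C)C[C@H](Cl)C[C@]2(C)[C@H]1CC(=O)N(C)OC | intermediate
11 | 6β-OTES Weinreb amide | C=C1C[C@@H](O[Si](CC)(CC)CC)[C@H]2C(C)(C)C[C@H](Cl)C[C@]2(C)[C@H]1CC(=O)N(C)OC | intermediate
12 | 6β-OTES C12 aldehyde | C=C1C[C@@H](O[Si](CC)(CC)CC)[C@H]2C(C)(C)C[C@H](Cl)C[C@]2(C)[C@H]1CC=O | intermediate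
13 | vinylmagnesium bromide | C=C[Mg]Br | starting material
14 | (12R)-allylic alcohol | C=C1C[C@@H](O[Si](CC)(CC)CC)[C@H]2C(C)(C)C[C@H](Cl)C[C@]2(C)[C@H]1C[C@@H](O)C=C | intermediate
15 | (12R,13S)-erythro epoxy alcohol | C=C1C[C@@H](O[Si](CC)(CC)CC)[C@H]2C(C)(C)C[C@H](Cl)C[C@]2(C)[C@H]1C[C@@H](O)[C@@H]1CO1 | intermediate
16 | (12S,13S)-epoxy 4-nitrobenzoate | C=C1C[C@@H](O[Si](CC)(CC)CC)[C@H]2C(C)(C)C[C@H](Cl)C[C@]2(C)[C@H]1C[C@H](OC(=O)c3ccc(cc3)[N+](=O)[O-])[C@@H]4CO4 | intermediate
17 | (12S,13S)-threo epoxy alcohol | C=C1C[C@@H](O[Si](CC)(CC)CC)[C@H]2C(C)(C)C[C@H](Cl)C[C@]2(C)[C@H]1C[C@H](O)[C@@H]1CO1 | intermediate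
18 | (12S,13S)-12-OTBS epoxide (key precursor) | C=C1C[C@@H](O[Si](CC)(CC)CC)[C@H]2C(C)(C)C[C@H](Cl)C[C@]2(C)[C@H]1C[C@H](O[Si](C)(C)C(C)(C)C)[C@@H]1CO1 | intermediate
19 | carbon monoxide | [C-]#[O+] | starting material
20 | (12S,13S)-β-lactone | C=C1C[C@@H](O[Si](CC)(CC)CC)[C@H]2C(C)(C)C[C@H](Cl)C[C@]2(C)[C@H]1C[C@H](O[Si](C)(C)C(C)(C)C)[C@@H]1CC(=O)O1 | intermediate
21 | (12S,13R)-succinic anhydride (key product) | C=C1C[C@@H](O[Si](CC)(CC)CC)[C@H]2C(C)(C)C[C@H](Cl)C[C@]2(C)[C@H]1C[C@H](O[Si](C)(C)C(C)(C)C)[C@H]1CC(=O)OC1=O | intermediate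
22 | ammonia | N | starting material
23 | amic acid, C15 amide/C16 acid | C=C1C[C@@H](O[Si](CC)(CC)CC)[C@H]2C(C)(C)C[C@H](Cl)C[C@]2(C)[C@H]1C[C@H](O[Si](C)(C)C(C)(C)C)[C@@H](CC(N)=O)C(=O)O | intermediate
24 | amic acid, C16 amide/C15 acid | C=C1C[C@@H](O[Si](CC)(CC)CC)[C@H]2C(C)(C)C[C@H](Cl)C[C@]2(C)[C@H]1C[C@H](O[Si](C)(C)C(C)(C)C)[C@@H](CC(=O)O)C(N)=O | intermediate
25 | 6β-OTES-12-OTBS imide | C=C1C[C@@H](O[Si](CC)(CC)CC)[C@H]2C(C)(C)C[C@H](Cl)C[C@]2(C)[C@H]1C[C@H](O[Si](C)(C)C(C)(C)C)[C@H]1CC(=O)NC1=O | intermediate
26 | 6β-hydroxy-12-OTBS imide | C=C1C[C@@H](O)[C@H]2C(C)(C)C[C@H](Cl)C[C@]2(C)[C@H]1C[C@H](O[Si](C)(C)C(C)(C)C)[C@H]1CC(=O)NC1=O | intermediate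
27 | 6-oxo-12-OTBS imide | C=C1CC(=O)[C@H]2C(C)(C)C[C@H](Cl)C[C@]2(C)[C@H]1C[C@H](O[Si](C)(C)C(C)(C)C)[C@H]1CC(=O)NC1=O | intermediate
28 | haterumaimide G | C=C1CC(=O)[C@H]2C(C)(C)C[C@H](Cl)C[C@]2(C)[C@H]1C[C@H](O)[C@H]1CC(=O)NC1=O | target

**Total step count:** 18. **Longest linear sequence:** 18 (from 1).

**Steps most likely to fail**

Step 14. The second insertion may stall at the β-lactone, because cobaltate has to attack a carbon that is branched and inductively deactivated by the neighbouring silyloxy group. Competing processes are Lewis-acid rearrangement of the oxirane to a carbonyl compound, elimination from the alkyl cobalt, and cobalt-hydride migration of the exocyclic alkene. The fallback sets out from aldehyde 12 and comes back at imide 25, building C12–C13 by an aldol instead of inserting CO. 3-Cyanopropanoic acid is coupled (PivCl, Et3N, LiCl) to (R)-4-benzyloxazolidin-2-one to give (R)-4-benzyl-3-(3-cyanopropanoyl)oxazolidin-2-one F1. Its Z-boron enolate (Bu2BOTf, iPr2NEt, CH2Cl2, −78 °C) adds to 12 in an Evans syn aldol to give the (12S,13R) aldol adduct F2, and TBSOTf/2,6-lutidine then gives the C12 silyl ether F3. Neutral platinum-catalysed nitrile hydration (EtOH/H2O) gives the primary carboxamide F4, whose nitrogen displaces the oxazolidinone at C16 (catalytic DBU if needed) and closes 25.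

Step 6. Site selectivity in the γ-deprotonation may be poor (C9–H against C17–H3). The proton may return at C17, or the β,γ-enone may reconjugate before it is reduced. The fallback sets out from alkene 5 (so it also bypasses steps 4 and 5) and comes back at enone 9, making the exocyclic dienolate regiospecifically by reduction. SeO2 (cat.)/TBHP gives the 7α-allylic alcohol F5, SOCl2 in Et2O transposes it (SNi′) to the 17-chloro-7-ene F6, and CrO3/3,5-dimethylpyrazole gives the 17-chloro-7-en-6-one F7. Zinc dust in Et2O/AcOH at 0 °C expels the γ-chloride to give the chlorozinc 6,8(17)-dienolate F8, whose protonation at C7 gives 9, which is reduced as in step 6 to 10.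

Step 16. Discrimination between the two silyl ethers may be lost, because crowding at C6 slows cleavage of the normally more labile group. The fallback sets out from 25 and comes back at target 28, moving the steric differentiation from deprotection to protection. Excess HF·pyridine removes both groups to give the 6β,12-diol imide F9, and TESCl/imidazole at 0 °C silylates only the accessible C12 hydroxyl to give the 12-OTES-6β-ol F10. Buffered Dess–Martin oxidation gives the 12-OTES-6-one F11, and HF·pyridine releases 28.

**Further compounds**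
F1 | step 14 | (R)-4-benzyl-3-(3-cyanopropanoyl)oxazolidin-2-one | N#CCCC(=O)N1[C@H](Cc2ccccc2)COC1=O
F2 | step 14 | (12S,13R) syn-aldol adduct | C=C1C[C@@H](O[Si](CC)(CC)CC)[C@H]2C(C)(C)C[C@H](Cl)C[C@]2(C)[C@H]1C[C@H](O)[C@@H](CC#N)C(=O)N1[C@H](Cc2ccccc2)COC1=O
F3 | step 14 | C12 TBS ether of the aldol adduct | C=C1C[C@@H](O[Si](CC)(CC)CC)[C@H]2C(C)(C)C[C@H](Cl)C[C@]2(C)[C@H]1C[C@H](O[Si](C)(C)C(C)(C)C)[C@@H](CC#N)C(=O)N1[C@H](Cc2ccccc2)COC1=O
F4 | step 14 | C15 primary carboxamide | C=C1C[C@@H](O[Si](CC)(CC)CC)[C@H]2C(C)(C)C[C@H](Cl)C[C@]2(C)[C@H]1C[C@H](O[Si](C)(C)C(C)(C)C)[C@@H](CC(N)=O)C(=O)N1[C@H](Cc2ccccc2)COC1=O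
F5 | step 6 | 2α-chloro-7α-hydroxy-8(17)-ene Weinreb amide | C=C1[C@H](O)C[C@H]2C(C)(C)C[C@H](Cl)C[C@]2(C)[C@H]1CC(=O)N(C)OC
F6 | step 6 | 2α,17-dichloro-7-ene Weinreb amide | ClCC1=CC[C@H]2C(C)(C)C[C@H](Cl)C[C@]2(C)[C@H]1CC(=O)N(C)OC
F7 | step 6 | 2α,17-dichloro-7-en-6-one Weinreb amide | ClCC1=CC(=O)[C@H]2C(C)(C)C[C@H](Cl)C[C@]2(C)[C@H]1CC(=O)N(C)OC
F8 | step 6 | chlorozinc 6,8(17)-dienolate | C=C1C=C(O[Zn]Cl)[C@H]2C(C)(C)C[C@H](Cl)C[C@]2(C)[C@H]1CC(=O)N(C)OC
F9 | step 16 | 6β,12-diol imide | C=C1C[C@@H](O)[C@H]2C(C)(C)C[C@H](Cl)C[C@]2(C)[C@H]1C[C@H](O)[C@H]1CC(=O)NC1=O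
F10 | step 16 | 12-OTES-6β-hydroxy imide | C=C1C[C@@H](O)[C@H]2C(C)(C)C[C@H](Cl)C[C@]2(C)[C@H]1C[C@H](O[Si](CC)(CC)CC)[C@H]1CC(=O)NC1=O
F11 | step 16 | 12-OTES-6-oxo imide | C=C1CC(=O)[C@H]2C(C)(C)C[C@H](Cl)C[C@]2(C)[C@H]1C[C@H](O[Si](CC)(CC)CC)[C@H]1CC(=O)NC1=O
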